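**Retrosynthetic overview**
1. No ring is built. 2-Allylphenol (1) becomes the central ring and two molecules of estragole (2) become the outer rings.
2. Key disconnection: both biaryl bonds (central C4–aryl and C6–aryl), cut together. The phenol is made electrophilic at C4/C6 as its O–iodine(III) derivative (3 from 1, then 5 from the mono-aryl phenol 4). Estragole attacks as the arene nucleophile through the carbon ortho to OMe, giving 6 in one flask.
3. Regiocontrol by design: only the central ring has a free OH, so only it is oxidised. It has exactly two free activated CH positions, and 2 has one kind of activated CH. Either order of the two arylations gives 6.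
4. Last disconnection: the two aryl O–CH3 bonds (BBr3, via borate 7) to macranthol (8).
5. Order of events: C–C (para), C–C (ortho), O-demethylation.

Assumption: macranthol has no stereocentre and its biaryl axes rotate freely, so it is achiral and no enantioselective step is needed.

**Step 1**
Reactants: 1 2-allylphenol; 2 estragole (4-allylanisole; two molecules are incorporated, used in excess)
Product: 6 2-allyl-4,6-bis(5-allyl-2-methoxyphenyl)phenol, via first aryloxy-λ3-iodane 3 (not isolated), via monoaryl phenol 4 (not isolated), via second aryloxy-λ3-iodane 5 (not isolated)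
Conditions: 1 (0.05 M), 2 (15 equiv), HFIP/CH2Cl2 (1:1), −40 °C; PhI(OAc)2 (1.05 equiv, slow addition); after 30 min PhI(OAc)2 (1.05 equiv), −40 → 0 °C
Reagents that add atoms: none
Why: Proposed new method: ligand exchange of the only free OH in the flask on PhI(OAc)2 gives the O–I(III) species 3, a phenoxenium (aryl enolonium) equivalent whose para and ortho carbons are electrophilic instead of nucleophilic; C2 of 2 (its only activated CH, para being blocked by allyl) attacks C4 with loss of PhI and acetate and the dienone tautomerises to 4, which is again the only phenol present, is re-oxidised to 5 (C4 now blocked, ipso capture by solvent being reversible for this aryl-stabilised oxenium) and is arylated at its last free ortho carbon C6 to give 6, so either order of the two arylations converges on 6 and no stereocentre is formed; the closest known reaction type is the iodine(III)-mediated oxidative cross-coupling of phenols with electron-rich arenes in fluoroalcohol solvents (aromatic-ring umpolung, oxidative Friedel–Crafts), used here twice in one flask with a mono-alkoxyarene.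

**Step 2**
Reactants: 6 2-allyl-4,6-bis(5-allyl-2-methoxyphenyl)phenol
Product: 8 macranthol, via aryl dibromoborate 7 (not isolated)
Conditions: BBr3 (5 equiv), CH2Cl2, −78 → 0 °C; then H2O
Reagents that add atoms: none
Why: BBr3 aryl methyl ether cleavage: boron binds each OMe oxygen, bromide removes the methyl group by SN2 and the aryl dibromoborates 7 are hydrolysed on work-up; low-temperature BBr3 is the usual way to demethylate allyl-bearing biaryl methyl ethers of the honokiol/magnolol type, and no stereocentre is involved.

**Compound list**
1 | 2-allylphenol | C=CCc1ccccc1O | starting material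
2 | estragole (1-allyl-4-methoxybenzene) | C=CCc1ccc(OC)cc1 | starting material
3 | acetoxy(2-allylphenoxy)(phenyl)-λ3-iodane | C=CCc1ccccc1OI(OC(C)=O)c1ccccc1 | intermediate
4 | 2-allyl-4-(5-allyl-2-methoxyphenyl)phenol | C=CCc1cc(-c2cc(CC=C)ccc2OC)ccc1O | intermediate
5 | acetoxy[2-allyl-4-(5-allyl-2-methoxyphenyl)phenoxy](phenyl)-λ3-iodane | C=CCc1cc(-c2cc(CC=C)ccc2OC)ccc1OI(OC(C)=O)c1ccccc1 | intermediate
6 | 2-allyl-4,6-bis(5-allyl-2-methoxyphenyl)phenol | C=CCc1cc(-c2cc(CC=C)ccc2OC)cc(-c2cc(CC=C)ccc2OC)c1O | intermediate
7 | tris(O-dibromoboryl) derivative of macranthol | C=CCc1cc(-c2cc(CC=C)ccc2OB(Br)Br)cc(-c2cc(CC=C)ccc2OB(Br)Br)c1OB(Br)Br | intermediate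
8 | macranthol, 2-allyl-4,6-bis(5-allyl-2-hydroxyphenyl)phenol (achiral) | C=CCc1cc(-c2cc(CC=C)ccc2O)cc(-c2cc(CC=C)ccc2O)c1O | target

**Total step count:** 2
**Longest linear sequence:** 2 (from 1)

**Steps most likely to fail**
The route has only two steps, so the two bond-forming events of step 1 are ranked separately.

1. Step 1, first biaryl bond (1 → 4). Estragole is only a moderate arene nucleophile. Unoxidised 1 and freshly formed 4 are better nucleophiles and give phenol–phenol dimers. HFIP or acetate can capture the phenoxenium equivalent, leading to quinone-type products. Iodine(III) can also trigger oxidative cyclisation of the o-allylphenol. Fallback: it sets out from 2. Ring bromination (NBS, MeCN, dark) gives 4-allyl-2-bromo-1-methoxybenzene F1. Suzuki coupling with commercial 4-hydroxyphenylboronic acid (Pd(PPh3)4, K2CO3, dioxane/H2O) gives 4-(5-allyl-2-methoxyphenyl)phenol F2. O-Allylation (allyl bromide, K2CO3, acetone) gives 4-allyl-2-[4-(allyloxy)phenyl]-1-methoxybenzene F3. Aromatic Claisen rearrangement (N,N-diethylaniline, 190 °C; both ortho positions are equivalent) comes back to the route at 4, now isolated. Compound 4 is then taken through the second half of step 1 (one portion of PhI(OAc)2, excess 2) to 6.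

2. Step 1, second biaryl bond (4 → 6). The oxenium from 4 is aryl-stabilised and so less electrophilic, and C6 is hindered. Product 6 can be over-oxidised if oxidant is in excess, and attack on the methoxyaryl ring of 5 is conceivable. Fallback: it sets out from 4, obtained by stopping step 1 after the first oxidant portion or from the fallback above. Amine-directed ortho-bromination (NBS, 10 mol% iPr2NH, CH2Cl2, 0 °C) gives 2-allyl-6-bromo-4-(5-allyl-2-methoxyphenyl)phenol F4. The boron partner, (5-allyl-2-methoxyphenyl)boronic acid F5, is made from F1 (n-BuLi, THF, −78 °C; B(OiPr)3; aqueous HCl). Suzuki coupling of F4 with F5 (Pd(OAc)2/SPhos, K3PO4, toluene/H2O, 80 °C) comes back to the route at 6.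

3. Step 2 (6 → 8). HBr formed in situ can add to the allyl groups, and the Lewis acid can cyclise the o-allylphenol to a 2-methyl-dihydrobenzofuran. Fallback: it sets out from 1 and replaces the methyl ethers by O-allyl ethers. Commercial 4-allylphenol is O-allylated (allyl bromide, K2CO3, acetone) to 1-allyl-4-(allyloxy)benzene F6. F6 is used in place of 2 in the step 1 protocol to give 2-allyl-4,6-bis[5-allyl-2-(allyloxy)phenyl]phenol F7. Neutral Pd(0)-catalysed O-deallylation (Pd(PPh3)4 5 mol%, morpholine, THF, rt), which leaves the C-allyl groups untouched, comes back to the route at 8.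

**Further compounds**
F1 | step 1 | 4-allyl-2-bromo-1-methoxybenzene | C=CCc1ccc(OC)c(Br)c1
F2 | step 1 | 4-(5-allyl-2-methoxyphenyl)phenol | C=CCc1ccc(OC)c(-c2ccc(O)cc2)c1
F3 | step 1 | 4-allyl-2-[4-(allyloxy)phenyl]-1-methoxybenzene | C=CCOc1ccc(-c2cc(CC=C)ccc2OC)cc1
F4 | step 1 | 2-allyl-6-bromo-4-(5-allyl-2-methoxyphenyl)phenol | C=CCc1cc(-c2cc(CC=C)ccc2OC)cc(Br)c1O
F5 | step 1 | (5-allyl-2-methoxyphenyl)boronic acid | C=CCc1ccc(OC)c(B(O)O)c1
F6 | step 2 | 1-allyl-4-(allyloxy)benzene | C=CCOc1ccc(CC=C)cc1
F7 | step 2 | 2-allyl-4,6-bis[5-allyl-2-(allyloxy)phenyl]phenol | C=CCc1cc(-c2cc(CC=C)ccc2OCC=C)cc(-c2cc(CC=C)ccc2OCC=C)c1O
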